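**Retrosynthetic overview**

1. The target is (13S)-15-stearoyloxy-labd-8(17)-en-19-oic acid. The last operations are stearoylation of the C15 hydroxyl and oxidation of the C19 carbinol to the acid; the C6 oxygen left by the ring closure is removed by Barton–McCombie deoxygenation.
2. The strategy rests on this feature: C10 is the β-carbon of an enone whose carbonyl is C6 (C5=C10 lies in ring A), and C9, with its neighbour C8=C17, is the γ-carbon of a 2-substituted (Z)-allylsilane (Si–C17–C8=C9). Forming C9–C10 therefore closes ring B (C5–C10), makes the quaternary C10 and leaves the C8=C17 methylidene.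
3. Ring order: ring A first (enantioenriched β-keto ester, then enol triflate), ring B in the key step. The precursor is joined at C5–C6 by Nozaki–Hiyama–Kishi coupling and oxidation.
4. The allylsilane arm comes from silylmethylcupration of a butynyl ether (C6–C9, C17) and alkylation at C9–C11 with an iodide cut from (S)-citronellol (C11–C16).
5. One repair: a 6β-alkoxide would lactonise onto the axial C19 ester. After ring closure both carbonyls are therefore reduced, C6 is deoxygenated with C19 silylated, and C19 is re-oxidised at the end.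

Key step: step 14

Remark on numbering: labdane numbering (ring A = C1–C5, C10; ring B = C5–C10; C18 methyl and C19 on C4; C20 on C10; C17 on C8; chain C11–C16 on C9) is used for the bicyclic compounds and for the carbons of their precursors.

Assumption: the (R)-valine tert-butyl ester enamine alkylated in toluene/HMPA is taken to give the (S) quaternary centre; if the sense is the opposite, the THF variant of the same alkylation, which reverses the face, or the (S)-auxiliary is used.

**Route**

Step 1
Reactants: 1 methyl 2-oxocyclohexane-1-carboxylate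
Product: 2 methyl 2-{[(2R)-1-tert-butoxy-3-methyl-1-oxobutan-2-yl]amino}cyclohex-1-ene-1-carboxylate
Conditions: D-valine tert-butyl ester, BF3·OEt2 (cat.), benzene, reflux, azeotropic removal of water
Reagents that add atoms: D-valine tert-butyl ester, CC(C)[C@@H](N)C(=O)OC(C)(C)C
Why: Acid-catalysed condensation of the β-keto ester with the primary amine gives the hydrogen-bonded vinylogous carbamate that carries the chiral auxiliary for the next step.

Step 2
Reactants: 2 valine-derived enamino ester
Product: 5 methyl (1S)-1-methyl-2-oxocyclohexane-1-carboxylate, via lithium azaenolate 3 (not isolated), via methylated imine 4 (not isolated)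
Conditions: LDA, toluene, −78 °C; HMPA (1 equiv), MeI, −78 to −50 °C; then 1 M aq. HCl, rt
Reagents that add atoms: iodomethane, CI; water, O
Why: Auxiliary-controlled alkylation of a chelated lithium azaenolate (chiral enamine alkylation of a β-keto ester) should let MeI enter on the face left open by the valine ester–lithium chelate and so set the quaternary centre (the future C4) as (S); mild acid hydrolysis of imine 4 returns the ketone and the auxiliary.

Step 3
Reactants: 5 methyl (1S)-1-methyl-2-oxocyclohexane-1-carboxylate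
Product: 7 methyl (1S)-1,3-dimethyl-2-oxocyclohexane-1-carboxylate (C3 epimers), via lithium enolate 6 (not isolated)
Conditions: LDA, THF, −78 °C; MeI, −78 to 0 °C
Reagents that add atoms: iodomethane, CI
Why: Kinetic enolate alkylation can occur only at C3 because C1 is quaternary, and the new C3 centre becomes sp2 in step 4, so its configuration does not matter.

Step 4
Reactants: 7 methyl (1S)-1,3-dimethyl-2-oxocyclohexane-1-carboxylate
Product: 9 methyl (1S)-1,3-dimethyl-2-(trifluoromethanesulfonyloxy)cyclohex-2-ene-1-carboxylate, via potassium enolate 8 (not isolated)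
Conditions: KHMDS, THF, −78 to 0 °C; PhNTf2, −78 °C to rt
Reagents that add atoms: N-phenylbis(trifluoromethanesulfonimide), O=S(=O)(N(c1ccccc1)S(=O)(=O)C(F)(F)F)C(F)(F)F
Why: Enolisation is possible only toward C3, so O-sulfonylation of the tetrasubstituted enolate should give a single enol triflate (future C5–OTf, C10–CH3) and leave the quaternary centre untouched.

Step 5
Reactants: 10 (S)-citronellol
Product: 11 tert-butyl{[(3S)-3,7-dimethyloct-6-en-1-yl]oxy}diphenylsilane
Conditions: TBDPSCl, imidazole, CH2Cl2, rt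
Reagents that add atoms: tert-butylchlorodiphenylsilane, CC(C)(C)[Si](Cl)(c1ccccc1)c1ccccc1
Why: Silylation of the primary alcohol installs a group that should survive ozone, iodine, organocopper, Lewis acid, hydride and base until step 19.

Step 6
Reactants: 11 citronellol TBDPS ether
Product: 13 (4S)-6-[(tert-butyldiphenylsilyl)oxy]-4-methylhexanal, via ozonide 12 (not isolated)
Conditions: O3, CH2Cl2, −78 °C (stopped at first blue colour); then PPh3, −78 °C to rt
Reagents that add atoms: ozone, [O-][O+]=O
Why: Ozonolysis of the electron-rich trisubstituted alkene with reductive work-up cuts off the isopropylidene group as acetone and does not touch the remote stereocentre.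

Step 7
Reactants: 13 (4S)-6-[(tert-butyldiphenylsilyl)oxy]-4-methylhexanal
Product: 14 (4S)-6-[(tert-butyldiphenylsilyl)oxy]-4-methylhexanoic acid
Conditions: NaClO2, NaH2PO4, 2-methyl-2-butene, t-BuOH/H2O, rt
Reagents that add atoms: sodium chlorite, [Na+].[O-]Cl=O
Why: Pinnick oxidation converts the aldehyde into the acid under buffered conditions that spare the silyl ether.

Step 8
Reactants: 14 (4S)-6-[(tert-butyldiphenylsilyl)oxy]-4-methylhexanoic acid
Product: 15 tert-butyl{[(3R)-5-iodo-3-methylpentyl]oxy}diphenylsilane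
Conditions: PhI(OAc)2, I2, cyclohexane, hν (tungsten lamp), reflux
Reagents that add atoms: iodine, II
Why: Hunsdiecker-type iododecarboxylation through the acyl hypoiodite gives a primary radical that is trapped by iodine, which shortens the chain by one carbon so that CH2I becomes C11; the stereocentre is unchanged and its descriptor turns to R only because of the iodine.

Step 9
Reactants: 16 tert-butyl(but-3-yn-1-yloxy)dimethylsilane (commercial; otherwise one silylation from but-3-yn-1-ol), 15 tert-butyl{[(3R)-5-iodo-3-methylpentyl]oxy}diphenylsilane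
Product: 18 tert-butyl{[(3S,6Z)-9-[(tert-butyldimethylsilyl)oxy]-3-methyl-7-[(trimethylsilyl)methyl]non-6-en-1-yl]oxy}diphenylsilane, via alkenylcopper 17 (not isolated)
Conditions: Me3SiCH2MgCl, CuBr·SMe2, Et2O/THF, −78 to 0 °C; 16, 0 °C to rt; then 15, HMPA, P(OEt)3, −30 °C to rt
Reagents that add atoms: (trimethylsilyl)methylmagnesium chloride, C[Si](C)(C)C[Mg]Cl
Why: syn-Carbocupration of the terminal alkyne puts Me3SiCH2 on the internal carbon (C8) and copper on the terminal carbon (C9), and alkylation of the alkenylcopper with the primary iodide with retention gives the (Z)-allylsilane in which C17 and C11 are cis; the bulky silyl ether is chosen so that the oxygen does not reverse the regiochemistry by chelation.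

Step 10
Reactants: 18 bis-silyl ether allylsilane
Product: 19 (3Z,7S)-9-[(tert-butyldiphenylsilyl)oxy]-7-methyl-3-[(trimethylsilyl)methyl]non-3-en-1-ol
Conditions: PPTS, MeOH, rt
Reagents that add atoms: none
Why: Mild acid methanolysis removes the primary TBS ether much faster than the TBDPS ether, and PPTS is too weak an acid to protodesilylate the allylsilane.

Step 11
Reactants: 19 (3Z,7S)-9-[(tert-butyldiphenylsilyl)oxy]-7-methyl-3-[(trimethylsilyl)methyl]non-3-en-1-ol
Product: 20 (3Z,7S)-9-[(tert-butyldiphenylsilyl)oxy]-7-methyl-3-[(trimethylsilyl)methyl]non-3-enal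
Conditions: DMP (triacetoxy periodinane), NaHCO3, CH2Cl2, 0 °C; used crude
Reagents that add atoms: none
Why: Buffered periodinane oxidation gives the β,γ-unsaturated aldehyde without acid or base strong enough to move the double bond, and the aldehyde is used at once.

Step 12
Reactants: 9 ring A enol triflate, 20 allylsilane aldehyde
Product: 21 methyl (1S)-2-{(3Z,7S)-9-[(tert-butyldiphenylsilyl)oxy]-1-hydroxy-7-methyl-3-[(trimethylsilyl)methyl]non-3-en-1-yl}-1,3-dimethylcyclohex-2-ene-1-carboxylate (C6 epimers)
Conditions: CrCl2 (4 equiv), NiCl2 (2 mol %), DMF, rt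
Reagents that add atoms: none
Why: Nozaki–Hiyama–Kishi coupling: nickel inserts into the C–OTf bond and passes the alkenyl group to chromium, which adds to the aldehyde (forming C5–C6) without enolising it and without touching the ester or the allylsilane; the carbinol is oxidised promptly because a γ-hydroxy ester of this kind can lactonise.

Step 13
Reactants: 21 allylic alcohol (C6 epimers)
Product: 22 methyl (1S)-2-{(3Z,7S)-9-[(tert-butyldiphenylsilyl)oxy]-7-methyl-3-[(trimethylsilyl)methyl]non-3-enoyl}-1,3-dimethylcyclohex-2-ene-1-carboxylate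
Conditions: DMP, NaHCO3, CH2Cl2, 0 °C to rt
Reagents that add atoms: none
Why: Buffered periodinane oxidation of the allylic alcohol removes the C6 stereocentre and gives the 2-acylcyclohexene without isomerising the skipped alkene.

Step 14
Reactants: 22 2-acylcyclohexene carrying the (Z)-allylsilane
Product: 24 methyl (4S,5R,9S,10R,13S)-15-[(tert-butyldiphenylsilyl)oxy]-6-oxolabd-8(17)-en-19-oate, via aluminium enolate 23 (not isolated)
Conditions: EtAlCl2 (3 equiv), toluene, −78 to −20 °C; quench with Et3N/MeOH at −78 °C, then pH 7 buffer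
Reagents that add atoms: none
Why: EtAlCl2 binds the C6 carbonyl and the allylsilane attacks C10 through its γ-carbon C9, the cation developing at C8 being stabilised by the C17–Si bond and collapsing to the C8=C17 methylidene with loss of Me3SiCl, which leaves aluminium enolate 23 to be protonated at C5 on quench. The closest known reaction type is the intramolecular Hosomi–Sakurai conjugate addition of 2-substituted allylsilanes to β,β-disubstituted enones, which forms six-membered rings and quaternary carbons; this tetrasubstituted acylcyclohexene itself has not been tried. Ring B (C5–C10) closes in the 6-endo-trig mode with the C6 carbonyl inside the new ring, which needs the s-trans enone rotamer that places C7 beside C20. At C10 the attack must come from the α face, so that the developing axial C20 lies syn to the axial C4 ester and not to the C4 methyl, a preference set by the (S) centre at C4; at C9 the Z geometry puts C11 equatorial and H9 axial in the chair-like array C5–C6–C7–C8–C9–C10; at C5 protonation of 23 from the α face, away from C20 and the ester, gives the trans ring fusion, which is also the more stable one. The step needs γ-attack to beat protodesilylation and the new β,γ-enone not to drift into conjugation: the ethyl–aluminium bond consumes adventitious acid, the quench is cold and buffered, and 24 is reduced at once in step 15.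

Step 15
Reactants: 24 6-oxo ester
Product: 25 (13S)-15-[(tert-butyldiphenylsilyl)oxy]labd-8(17)-ene-6β,19-diol
Conditions: LiAlH4, THF, 0 °C to rt
Reagents that add atoms: none
Why: Hydride should attack C6 from the α face (the β face is screened by C20 and the axial C4 substituent); because the resulting 6β-alkoxide closes onto the axial ester, the ester is not kept but reduced with it (directly or through the lactone) to the C19 carbinol, which also ends the risk of alkene migration.

Step 16
Reactants: 25 6β,19-diol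
Product: 26 (13S)-19-[(tert-butyldimethylsilyl)oxy]-15-[(tert-butyldiphenylsilyl)oxy]labd-8(17)-en-6β-ol
Conditions: TBSCl, imidazole, DMF, rt
Reagents that add atoms: tert-butylchlorodimethylsilane, CC(C)(C)[Si](C)(C)Cl
Why: The primary C19 hydroxyl is silylated selectively because the axial 6β-hydroxyl is flanked by C20 and the C4 substituents.

Step 17
Reactants: 26 6β-alcohol
Product: 28 O-[(13S)-19-(tert-butyldimethylsilyloxy)-15-(tert-butyldiphenylsilyloxy)labd-8(17)-en-6β-yl] S-methyl dithiocarbonate, via sodium xanthate 27 (not isolated)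
Conditions: NaH, imidazole (cat.), THF, 0 °C to rt; CS2; then MeI
Reagents that add atoms: carbon disulfide, S=C=S; iodomethane, CI
Why: Xanthate formation, the first half of the Barton–McCombie deoxygenation, uses the small electrophile CS2, which should reach the hindered axial alkoxide.

Step 18
Reactants: 28 6β-xanthate
Product: 29 (13S)-19-[(tert-butyldimethylsilyl)oxy]-15-[(tert-butyldiphenylsilyl)oxy]labd-8(17)-ene
Conditions: Bu3SnH, AIBN (cat.), toluene, 100 °C
Reagents that add atoms: none
Why: Barton–McCombie radical cleavage of the C6–O bond gives a secondary radical that is reduced by the stannane, while the 1,1-disubstituted alkene and both silyl ethers are inert to the chain.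

Step 19
Reactants: 29 bis-silyl ether
Product: 30 (13S)-labd-8(17)-ene-15,19-diol
Conditions: TBAF, THF, rt to 50 °C
Reagents that add atoms: none
Why: Fluoride cleaves both silyl ethers in one operation and affects nothing else in the molecule.

Step 20
Reactants: 30 15,19-diol, 31 stearic acid
Product: 33 (13S)-19-hydroxylabd-8(17)-en-15-yl octadecanoate, via stearoyl chloride 32 (not isolated)
Conditions: 31, (COCl)2, DMF (cat.), CH2Cl2, rt, then evaporation; 30 (1 equiv), pyridine, CH2Cl2, −20 to 0 °C
Reagents that add atoms: none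
Why: Acylation with one equivalent of the acid chloride should take the unhindered primary C15 hydroxyl much faster than the neopentyl, axial C19 hydroxyl.

Step 21
Reactants: 33 C15 stearate with free C19 carbinol
Product: 34 (13S)-19-oxolabd-8(17)-en-15-yl octadecanoate
Conditions: DMP, NaHCO3, CH2Cl2, rt
Reagents that add atoms: none
Why: Periodinane oxidation of the neopentyl carbinol gives an aldehyde on the quaternary C4, which cannot epimerise, and leaves the ester and the alkene alone.

Step 22
Reactants: 34 C19 aldehyde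
Product: 35 (4S,5R,9S,10R,13S)-15-(octadecanoyloxy)labd-8(17)-en-19-oic acid (target)
Conditions: NaClO2, NaH2PO4, 2-methyl-2-butene, t-BuOH/THF/H2O, rt
Reagents that add atoms: sodium chlorite, [Na+].[O-]Cl=O
Why: Pinnick oxidation converts the hindered aldehyde into the acid while 2-methyl-2-butene intercepts the hypochlorous acid that would otherwise attack the exocyclic alkene.

**Compound list**

1 | methyl 2-oxocyclohexane-1-carboxylate | COC(=O)C1CCCCC1=O | starting material
2 | methyl 2-{[(2R)-1-tert-butoxy-3-methyl-1-oxobutan-2-yl]amino}cyclohex-1-ene-1-carboxylate | COC(=O)C1=C(N[C@H](C(C)C)C(=O)OC(C)(C)C)CCCC1 | intermediate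
3 | N-lithio derivative of 2 (lithium azaenolate) | COC(=O)C1=C(N([Li])[C@H](C(C)C)C(=O)OC(C)(C)C)CCCC1 | intermediate
4 | methyl (1S)-2-{[(2R)-1-tert-butoxy-3-methyl-1-oxobutan-2-yl]imino}-1-methylcyclohexane-1-carboxylate | COC(=O)[C@@]1(C)CCCCC1=N[C@H](C(C)C)C(=O)OC(C)(C)C | intermediate
5 | methyl (1S)-1-methyl-2-oxocyclohexane-1-carboxylate | COC(=O)[C@@]1(C)CCCCC1=O | intermediate
6 | lithium enolate of 5 | COC(=O)[C@@]1(C)CCCC=C1O[Li] | intermediate
7 | methyl (1S)-1,3-dimethyl-2-oxocyclohexane-1-carboxylate (C3 epimers) | COC(=O)[C@@]1(C)CCCC(C)C1=O | intermediate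
8 | potassium enolate of 7 | COC(=O)[C@@]1(C)CCCC(C)=C1O[K] | intermediate
9 | methyl (1S)-1,3-dimethyl-2-(trifluoromethanesulfonyloxy)cyclohex-2-ene-1-carboxylate | COC(=O)[C@@]1(C)CCCC(C)=C1OS(=O)(=O)C(F)(F)F | intermediate
10 | (S)-citronellol | CC(C)=CCC[C@H](C)CCO | starting material
11 | tert-butyl{[(3S)-3,7-dimethyloct-6-en-1-yl]oxy}diphenylsilane | CC(C)=CCC[C@H](C)CCO[Si](c1ccccc1)(c1ccccc1)C(C)(C)C | intermediate
12 | ozonide of 11 (3,3-dimethyl-1,2,4-trioxolane carrying the C11–C15 chain at C5) | CC1(C)OOC(CC[C@H](C)CCO[Si](c2ccccc2)(c2ccccc2)C(C)(C)C)O1 | intermediate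
13 | (4S)-6-[(tert-butyldiphenylsilyl)oxy]-4-methylhexanal | O=CCC[C@H](C)CCO[Si](c1ccccc1)(c1ccccc1)C(C)(C)C | intermediate
14 | (4S)-6-[(tert-butyldiphenylsilyl)oxy]-4-methylhexanoic acid | OC(=O)CC[C@H](C)CCO[Si](c1ccccc1)(c1ccccc1)C(C)(C)C | intermediate
15 | tert-butyl{[(3R)-5-iodo-3-methylpentyl]oxy}diphenylsilane | ICC[C@H](C)CCO[Si](c1ccccc1)(c1ccccc1)C(C)(C)C | intermediate
16 | tert-butyl(but-3-yn-1-yloxy)dimethylsilane | C#CCCO[Si](C)(C)C(C)(C)C | starting material
17 | {(1Z)-4-[(tert-butyldimethylsilyl)oxy]-2-[(trimethylsilyl)methyl]but-1-en-1-yl}copper | [Cu]/C=C(\C[Si](C)(C)C)CCO[Si](C)(C)C(C)(C)C | intermediate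
18 | tert-butyl{[(3S,6Z)-9-[(tert-butyldimethylsilyl)oxy]-3-methyl-7-[(trimethylsilyl)methyl]non-6-en-1-yl]oxy}diphenylsilane | C[Si](C)(C)C/C(CCO[Si](C)(C)C(C)(C)C)=C\CC[C@H](C)CCO[Si](c1ccccc1)(c1ccccc1)C(C)(C)C | intermediate
19 | (3Z,7S)-9-[(tert-butyldiphenylsilyl)oxy]-7-methyl-3-[(trimethylsilyl)methyl]non-3-en-1-ol | C[Si](C)(C)C/C(CCO)=C\CC[C@H](C)CCO[Si](c1ccccc1)(c1ccccc1)C(C)(C)C | intermediate
20 | (3Z,7S)-9-[(tert-butyldiphenylsilyl)oxy]-7-methyl-3-[(trimethylsilyl)methyl]non-3-enal | C[Si](C)(C)C/C(CC=O)=C\CC[C@H](C)CCO[Si](c1ccccc1)(c1ccccc1)C(C)(C)C | intermediate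
21 | methyl (1S)-2-{(3Z,7S)-9-[(tert-butyldiphenylsilyl)oxy]-1-hydroxy-7-methyl-3-[(trimethylsilyl)methyl]non-3-en-1-yl}-1,3-dimethylcyclohex-2-ene-1-carboxylate (C6 epimers) | CC1=C(C(O)C/C(C[Si](C)(C)C)=C/CC[C@H](C)CCO[Si](c2ccccc2)(c2ccccc2)C(C)(C)C)[C@@](C)(C(=O)OC)CCC1 | intermediate
22 | methyl (1S)-2-{(3Z,7S)-9-[(tert-butyldiphenylsilyl)oxy]-7-methyl-3-[(trimethylsilyl)methyl]non-3-enoyl}-1,3-dimethylcyclohex-2-ene-1-carboxylate | CC1=C(C(=O)C/C(C[Si](C)(C)C)=C/CC[C@H](C)CCO[Si](c2ccccc2)(c2ccccc2)C(C)(C)C)[C@@](C)(C(=O)OC)CCC1 | intermediate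
23 | chloro(ethyl)aluminium C5=C6 enolate of 24 | C=C1CC(O[Al](Cl)CC)=C2[C@@](C)(C(=O)OC)CCC[C@]2(C)[C@H]1CC[C@H](C)CCO[Si](c1ccccc1)(c1ccccc1)C(C)(C)C | intermediate
24 | methyl (4S,5R,9S,10R,13S)-15-[(tert-butyldiphenylsilyl)oxy]-6-oxolabd-8(17)-en-19-oate | C=C1CC(=O)[C@@H]2[C@](C)(CCC[C@]2(C)C(=O)OC)[C@H]1CC[C@H](C)CCO[Si](c1ccccc1)(c1ccccc1)C(C)(C)C | intermediate
25 | (13S)-15-[(tert-butyldiphenylsilyl)oxy]labd-8(17)-ene-6β,19-diol | C=C1C[C@@H](O)[C@@H]2[C@](C)(CCC[C@]2(C)CO)[C@H]1CC[C@H](C)CCO[Si](c1ccccc1)(c1ccccc1)C(C)(C)C | intermediate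
26 | (13S)-19-[(tert-butyldimethylsilyl)oxy]-15-[(tert-butyldiphenylsilyl)oxy]labd-8(17)-en-6β-ol | C=C1C[C@@H](O)[C@@H]2[C@](C)(CCC[C@]2(C)CO[Si](C)(C)C(C)(C)C)[C@H]1CC[C@H](C)CCO[Si](c1ccccc1)(c1ccccc1)C(C)(C)C | intermediate
27 | sodium O-(6β-yl) dithiocarbonate of 26 | C=C1C[C@@H](OC(=S)S[Na])[C@@H]2[C@](C)(CCC[C@]2(C)CO[Si](C)(C)C(C)(C)C)[C@H]1CC[C@H](C)CCO[Si](c1ccccc1)(c1ccccc1)C(C)(C)C | intermediate
28 | O-[(13S)-19-(tert-butyldimethylsilyloxy)-15-(tert-butyldiphenylsilyloxy)labd-8(17)-en-6β-yl] S-methyl dithiocarbonate | C=C1C[C@@H](OC(=S)SC)[C@@H]2[C@](C)(CCC[C@]2(C)CO[Si](C)(C)C(C)(C)C)[C@H]1CC[C@H](C)CCO[Si](c1ccccc1)(c1ccccc1)C(C)(C)C | intermediate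
29 | (13S)-19-[(tert-butyldimethylsilyl)oxy]-15-[(tert-butyldiphenylsilyl)oxy]labd-8(17)-ene | C=C1CC[C@@H]2[C@](C)(CCC[C@]2(C)CO[Si](C)(C)C(C)(C)C)[C@H]1CC[C@H](C)CCO[Si](c1ccccc1)(c1ccccc1)C(C)(C)C | intermediate
30 | (13S)-labd-8(17)-ene-15,19-diol | C=C1CC[C@@H]2[C@](C)(CCC[C@]2(C)CO)[C@H]1CC[C@H](C)CCO | intermediate
31 | stearic acid | CCCCCCCCCCCCCCCCCC(=O)O | starting material
32 | stearoyl chloride | CCCCCCCCCCCCCCCCCC(=O)Cl | intermediate
33 | (13S)-19-hydroxylabd-8(17)-en-15-yl octadecanoate | C=C1CC[C@@H]2[C@](C)(CCC[C@]2(C)CO)[C@H]1CC[C@H](C)CCOC(=O)CCCCCCCCCCCCCCCCC | intermediate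
34 | (13S)-19-oxolabd-8(17)-en-15-yl octadecanoate | C=C1CC[C@@H]2[C@](C)(CCC[C@]2(C)C=O)[C@H]1CC[C@H](C)CCOC(=O)CCCCCCCCCCCCCCCCC | intermediate
35 | (4S,5R,9S,10R,13S)-15-(octadecanoyloxy)labd-8(17)-en-19-oic acid | C=C1CC[C@@H]2[C@](C)(CCC[C@]2(C)C(=O)O)[C@H]1CC[C@H](C)CCOC(=O)CCCCCCCCCCCCCCCCC | target

**Step count**

Total: 22 steps. Longest linear sequence: 18 steps (steps 5–22, from (S)-citronellol).

**Steps most likely to fail, with fallbacks**

1. Step 14 (ring B closure). The acyl group of 22 is twisted out of the C5=C10 plane, so protodesilylation of the allylsilane may outrun attack on the hindered C10; the attack may also take the β face, or the exocyclic alkene may drift into conjugation with C6. The fallback sets out from 21 and comes back at 26: C9–C10 is made by an anionic oxy-Cope rearrangement and ring B is then closed at C6–C7 by an allylsilane–aldehyde addition. The ester is reduced first, because the potassium alkoxide of 21 would lactonise onto it. The (6S)-epimer of 21 (separated by chromatography; the other epimer is recycled through 22) is reduced with LiAlH4 in THF to the (6S)-diol F1. Its primary hydroxyl is silylated (TBSCl, imidazole) to the C19 TBS ether F2. KH and 18-crown-6 in THF then trigger the [3,3] shift of the 1,5-dien-3-olate C10=C5–C6(O−)–C7–C8=C9. In the chair with the alkoxide equatorial, C9 bonds to the α face of C10 with C20 and H9 anti, and protonation gives the 6,7-seco aldehyde F3, whose new allylsilane has C7 as its free terminus. SnCl4 in CH2Cl2 at −78 °C closes ring B onto the aldehyde to the 6-carbinol F4. DMP oxidation gives the 19-silyloxy 6-ketone F5, whose C5 equilibrates to the trans-fused isomer, and NaBH4 in MeOH delivers hydride from the α face to give 26.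

2. Step 9 (silylmethylcupration and alkylation). The silylmethyl group may add with the wrong regiochemistry, or alkenylcopper 17 may decompose before the unactivated iodide alkylates it. The fallback sets out from 16 (through 17) and comes back at 18. Alkenylcopper 17 is quenched with I2 at −40 °C to the (Z)-alkenyl iodide F6, which can be purified and its geometry checked. Iodide 15 is converted with zinc dust and LiCl in THF into the alkylzinc iodide F7. Negishi coupling of F6 and F7 (Pd(dppf)Cl2, THF, 50 °C) gives 18 with retention of the alkene geometry.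

3. Step 17 (xanthate at the 6β-hydroxyl). The axial alkoxide, flanked by C20 and the C19 silyloxymethyl group, may add to CS2 only slowly or may take over the silyl group from O19. The fallback sets out from 25 and comes back at 30. Diol 25 is heated with 1,1′-thiocarbonyldiimidazole and DMAP in toluene to give the cyclic 6β,19-thionocarbonate F8; the unhindered C19 hydroxyl reacts first and the second C–O bond forms intramolecularly. Bu3SnH and AIBN in toluene at 100 °C cleave the C6–O bond, because the secondary radical is preferred over the primary one, and K2CO3 in MeOH frees the C19 alcohol F9. TBAF in THF then gives 30.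

**Further compounds**

F1 | step 14 | {(1S)-2-[(1S,3Z,7S)-9-[(tert-butyldiphenylsilyl)oxy]-1-hydroxy-7-methyl-3-[(trimethylsilyl)methyl]non-3-en-1-yl]-1,3-dimethylcyclohex-2-en-1-yl}methanol | CC1=C([C@@H](O)C/C(C[Si](C)(C)C)=C/CC[C@H](C)CCO[Si](c2ccccc2)(c2ccccc2)C(C)(C)C)[C@@](C)(CO)CCC1
F2 | step 14 | primary tert-butyldimethylsilyl ether of F1 | CC1=C([C@@H](O)C/C(C[Si](C)(C)C)=C/CC[C@H](C)CCO[Si](c2ccccc2)(c2ccccc2)C(C)(C)C)[C@@](C)(CO[Si](C)(C)C(C)(C)C)CCC1
F3 | step 14 | (13S)-19-[(tert-butyldimethylsilyl)oxy]-15-[(tert-butyldiphenylsilyl)oxy]-17-(trimethylsilyl)-6,7-secolabd-7-en-6-al (C5 epimers) | O=CC1[C@@](C)(CO[Si](C)(C)C(C)(C)C)CCC[C@]1(C)[C@@H](CC[C@H](C)CCO[Si](c1ccccc1)(c1ccccc1)C(C)(C)C)C(=C)C[Si](C)(C)C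
F4 | step 14 | (13S)-19-[(tert-butyldimethylsilyl)oxy]-15-[(tert-butyldiphenylsilyl)oxy]labd-8(17)-en-6-ol (C5 and C6 epimers) | C=C1CC(O)C2[C@](C)(CCC[C@]2(C)CO[Si](C)(C)C(C)(C)C)[C@H]1CC[C@H](C)CCO[Si](c1ccccc1)(c1ccccc1)C(C)(C)C
F5 | step 14 | (13S)-19-[(tert-butyldimethylsilyl)oxy]-15-[(tert-butyldiphenylsilyl)oxy]labd-8(17)-en-6-one (trans-fused) | C=C1CC(=O)[C@@H]2[C@](C)(CCC[C@]2(C)CO[Si](C)(C)C(C)(C)C)[C@H]1CC[C@H](C)CCO[Si](c1ccccc1)(c1ccccc1)C(C)(C)C
F6 | step 9 | tert-butyl{[(3Z)-4-iodo-3-[(trimethylsilyl)methyl]but-3-en-1-yl]oxy}dimethylsilane | I/C=C(\C[Si](C)(C)C)CCO[Si](C)(C)C(C)(C)C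
F7 | step 9 | {(3R)-5-[(tert-butyldiphenylsilyl)oxy]-3-methylpentyl}zinc iodide | I[Zn]CC[C@H](C)CCO[Si](c1ccccc1)(c1ccccc1)C(C)(C)C
F8 | step 17 | cyclic 6β,19-thionocarbonate of 25 | C=C1C[C@H]3OC(=S)OC[C@@]4(C)CCC[C@](C)([C@H]1CC[C@H](C)CCO[Si](c1ccccc1)(c1ccccc1)C(C)(C)C)[C@@H]34
F9 | step 17 | (13S)-15-[(tert-butyldiphenylsilyl)oxy]labd-8(17)-en-19-ol | C=C1CC[C@@H]2[C@](C)(CCC[C@]2(C)CO)[C@H]1CC[C@H](C)CCO[Si](c1ccccc1)(c1ccccc1)C(C)(C)C
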